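**Retrosynthetic overview**

1. Target ⇒ (desilylation and acetonide hydrolysis; Mizoroki–Heck at benzofuran C4; allyl ester removal) ⇒ bromo cis-dihydrobenzofuran 23. Its furan ring (C2–C3 bond) is closed by dirhodium-carbenoid C–H insertion of aryldiazoacetate 22. The O5–acyl bond is made earlier, on the stereocenter-free arylacetic acid 20, so the labile cis C3 center is never acylated.
2. Acid 20 ⇐ (2,3-dimethoxyphenyl)acetic acid. A lactone ring that is not in the target (benzofuranone 13) is made on purpose to mask O2 and the carboxyl, so that only O3 is silylated. It is then opened and O2 is benzylated with alcohol 17.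
3. Shikimate alcohol 9 ⇐ cyclohexene 7 ⇐ aldehyde–phosphonoacetate 5 + glycolaldehyde 4 (key step); 5 ⇐ 4 + 2-phosphonoacrylate 3 (enamine Michael addition, sets C5).
4. Enabling feature: in the cyclohexene ring, C2 is both the β-carbon of the C1=C2 enoate (C1 bears the carboxyl; olefination retron) and the carbonyl-level carbon of the C2–C3(O)–C4(OH) array (aldol retron). C2–C3 is therefore one glycolaldehyde unit, stitched to the C4–C5–C6–C1 chain by enamine aldol (C3–C4) and ring-closing Horner–Wadsworth–Emmons olefination (C1=C2) in one flask.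
5. Ring order: cyclohexene (step 3), dioxolane (step 5), temporary lactone (step 7, opened in step 11), dihydrofuran (step 15).

Key step: step 3

Remark on the target: the SMILES defines the 2,3-cis-dihydrobenzofuran (2S,3R; aryl and acyl on the same face) esterified at O5 of natural-configuration shikimic acid. This isomer can epimerize to trans by C3 enolization (base) or C2–O ionization (strong acid, or a free para-phenoxide), so it is created late and only near-neutral or weakly acidic conditions follow. TBS = tert-butyldimethylsilyl, TBSO = tert-butyldimethylsilyloxy.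

Assumption: Rh2(R-PTTL)4 is assumed to give the (2S,3R) sense in step 15; should the sense be opposite, the (S)-configured catalyst is used instead.

**Route**

Step 1
Reactants: 1 allyl 2-(diethoxyphosphoryl)acetate
Product: 3 allyl 2-(diethoxyphosphoryl)acrylate, via hydroxymethyl adduct 2 (not isolated)
Conditions: (CH2O)n, piperidine (cat.), MeOH, reflux; then TsOH·H2O (cat.), toluene, reflux (Dean–Stark)
Reagents that add atoms: paraformaldehyde (formaldehyde), C=O
Why: Knoevenagel-type hydroxymethylation of the phosphonoacetate followed by acid-catalysed dehydration is the standard entry to 2-phosphonoacrylates and creates no stereocenter.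

Step 2
Reactants: 3 allyl 2-(diethoxyphosphoryl)acrylate; 4 (tert-butyldimethylsilyloxy)acetaldehyde
Product: 5 allyl (4R)-4-(TBSO)-2-(diethoxyphosphoryl)-5-oxopentanoate (both C2 epimers)
Conditions: (S)-2-[diphenyl(trimethylsilyloxy)methyl]pyrrolidine (10 mol%), CHCl3, 0 °C → rt; short silica filtration, used at once
Reagents that add atoms: none
Why: Enamine Michael addition of an aldehyde to a 2-phosphonoacrylate under diarylprolinol silyl ether catalysis, in which the E-enamine of 4 is attacked on the face remote from the diphenyl(silyloxy)methyl group, setting the α-silyloxy carbon (future shikimate C5) as R, while the phosphonate-bearing carbon is an inconsequential epimer mixture.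

Step 3
Reactants: 5 allyl (4R)-4-(TBSO)-2-(diethoxyphosphoryl)-5-oxopentanoate; 4 (tert-butyldimethylsilyloxy)acetaldehyde
Product: 7 allyl (3R,4S,5R)-3,5-bis(TBSO)-4-hydroxycyclohex-1-ene-1-carboxylate, via aldol adduct 6 (not isolated)
Conditions: L-proline (20 mol%), DMF, 4 °C, 4 (1.5 equiv) added by syringe pump; then Cs2CO3 (1.5 equiv), 0 °C
Reagents that add atoms: none
Why: Proposed new method: L-proline converts unbranched 4 into an E-enamine that adds to the aldehyde of 5 through the carboxylic-acid-directed chair transition state (C3–C4 bond, anti-aldol); Cs2CO3 then deprotonates the phosphonoacetate of 6, whose carbanion adds 6-exo-trig to the new α-silyloxy aldehyde and collapses through the oxaphosphetane to the C1=C2 enoate, so the carbocycle is closed by intramolecular Horner–Wadsworth–Emmons olefination with a necessarily cis endocyclic alkene. The closest known reactions are the proline-catalysed anti-selective cross-aldol of α-silyloxy aldehyde donors and the one-pot amine-catalysed Michael/intramolecular Horner–Wadsworth–Emmons annulation to cyclohexenecarboxylates; new is their union as a formal (4+2) aldol/olefination annulation on an acceptor that already carries the phosphonoacetate. C3 and C4 are set by the catalyst (L-proline gives the 3S,4S anti adduct, which is the cis-3,4-diol of the ring), C5 is carried in from step 2, and the 4,5-threo relationship corresponds to pairing an L-proline enamine with an (R)-2-oxy aldehyde. The step needs cross- over self-aldol selectivity, secured because α-branched 5 forms an enamine only reluctantly and so acts as acceptor while 4 is kept at low concentration, and it needs ring closure to outrun retro-aldol, β-elimination and intermolecular olefination, which the six-membered transition state and the mild base at 0 °C should secure.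

Step 4
Reactants: 7 allyl (3R,4S,5R)-3,5-bis(TBSO)-4-hydroxycyclohex-1-ene-1-carboxylate
Product: 8 allyl (3R,4S,5R)-3,4,5-trihydroxycyclohex-1-ene-1-carboxylate (allyl shikimate)
Conditions: HF (48% aq.), MeCN, 0 °C → rt
Reagents that add atoms: none
Why: Aqueous HF cleaves secondary silyl ethers without touching the allyl enoate, and any 1,2-silyl migration under the basic olefination conditions converges on the same triol with no stereocenter affected.

Step 5
Reactants: 8 allyl shikimate
Product: 9 allyl (3aR,7R,7aS)-7-hydroxy-2,2-dimethyl-3a,6,7,7a-tetrahydro-1,3-benzodioxole-5-carboxylate (allyl 3,4-O-isopropylideneshikimate)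
Conditions: 2,2-dimethoxypropane, CSA (cat.), acetone, rt
Reagents that add atoms: 2,2-dimethoxypropane, COC(C)(C)OC
Why: Acid-catalysed transketalization selects the cis-3,4-diol (cis-fused dioxolane) over the trans-4,5-diol, as is standard for shikimate esters, leaving O5–H free.

Step 6
Reactants: 10 (2,3-dimethoxyphenyl)acetic acid
Product: 11 (6-bromo-2,3-dimethoxyphenyl)acetic acid
Conditions: NBS, MeCN, 0 °C → rt
Reagents that add atoms: N-bromosuccinimide, O=C1CCC(=O)N1Br
Why: Electrophilic aromatic bromination goes para to the 3-methoxy group (C6), because the 2-methoxy group is twisted out of conjugation by its two ortho neighbours, as in the bromination of 2,3-dimethoxytoluene.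

Step 7
Reactants: 11 (6-bromo-2,3-dimethoxyphenyl)acetic acid
Product: 13 4-bromo-7-hydroxy-1-benzofuran-2(3H)-one, via dihydroxy acid 12 (not isolated)
Conditions: BBr3 (4 equiv), CH2Cl2, −78 °C → rt; H2O; then TsOH·H2O (cat.), toluene, reflux
Reagents that add atoms: none
Why: BBr3 cleaves both aryl methyl ethers and the resulting 2-hydroxyphenylacetic acid lactonizes under acid, giving a temporary five-membered ring that masks O2 and the carboxyl so that only the O3 phenol is free.

Step 8
Reactants: 13 4-bromo-7-hydroxy-1-benzofuran-2(3H)-one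
Product: 14 4-bromo-7-(TBSO)-1-benzofuran-2(3H)-one
Conditions: TBSCl, imidazole, CH2Cl2, 0 °C → rt
Reagents that add atoms: tert-butyldimethylsilyl chloride, CC(C)(C)[Si](C)(C)Cl
Why: Imidazole-mediated silylation of the only free phenol is a standard protection, and the weak base does not enolize the lactone.

Step 9
Reactants: 15 3,4-dihydroxybenzaldehyde
Product: 16 3,4-bis(TBSO)benzaldehyde
Conditions: TBSCl (2.3 equiv), imidazole, DMF, rt
Reagents that add atoms: tert-butyldimethylsilyl chloride, CC(C)(C)[Si](C)(C)Cl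
Why: Standard silylation of both phenols of the catechol.

Step 10
Reactants: 16 3,4-bis(TBSO)benzaldehyde
Product: 17 [3,4-bis(TBSO)phenyl]methanol
Conditions: NaBH4, MeOH/THF, 0 °C
Reagents that add atoms: none
Why: Borohydride reduction of the aldehyde is fast at 0 °C and the aryl silyl ethers survive the short exposure.

Step 11
Reactants: 14 4-bromo-7-(TBSO)-1-benzofuran-2(3H)-one; 17 [3,4-bis(TBSO)phenyl]methanol
Product: 19 allyl [6-bromo-2-{[3,4-bis(TBSO)phenyl]methoxy}-3-(TBSO)phenyl]acetate, via hydroxy ester 18 (not isolated)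
Conditions: allyl alcohol (solvent), CSA (5 mol%), 40 °C; NaHCO3, concentrate; then 17, PPh3, DIAD, THF, 0 °C → rt
Reagents that add atoms: allyl alcohol, C=CCO
Why: Acid-catalysed alcoholysis opens the phenolic lactone to hydroxy ester 18, which is used at once in a Mitsunobu etherification with the benzylic alcohol under neutral conditions that avoid a free phenoxide and hence silyl scrambling.

Step 12
Reactants: 19 allyl [6-bromo-2-{[3,4-bis(TBSO)phenyl]methoxy}-3-(TBSO)phenyl]acetate
Product: 20 [6-bromo-2-{[3,4-bis(TBSO)phenyl]methoxy}-3-(TBSO)phenyl]acetic acid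
Conditions: Pd(PPh3)4 (3 mol%), morpholine, THF, rt
Reagents that add atoms: none
Why: Tsuji–Trost allyl transfer from the ester to morpholine with zerovalent palladium is neutral and does not touch the aryl bromide or the silyl ethers at room temperature.

Step 13
Reactants: 20 [6-bromo-2-{[3,4-bis(TBSO)phenyl]methoxy}-3-(TBSO)phenyl]acetic acid; 9 allyl 3,4-O-isopropylideneshikimate
Product: 21 allyl (3aR,7R,7aS)-7-({[6-bromo-2-{[3,4-bis(TBSO)phenyl]methoxy}-3-(TBSO)phenyl]acetyl}oxy)-2,2-dimethyl-3a,6,7,7a-tetrahydro-1,3-benzodioxole-5-carboxylate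
Conditions: EDC·HCl, DMAP (cat.), CH2Cl2, 0 °C → rt
Reagents that add atoms: none
Why: Steglich esterification of an arylacetic acid that has no stereocenter puts the O5 ester bond in place before the epimerizable C3 center exists.

Step 14
Reactants: 21 arylacetate ester of allyl 3,4-O-isopropylideneshikimate
Product: 22 allyl (3aR,7R,7aS)-7-({diazo[6-bromo-2-{[3,4-bis(TBSO)phenyl]methoxy}-3-(TBSO)phenyl]acetyl}oxy)-2,2-dimethyl-3a,6,7,7a-tetrahydro-1,3-benzodioxole-5-carboxylate
Conditions: p-ABSA, DBU, dry MeCN, 0 °C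
Reagents that add atoms: 4-acetamidobenzenesulfonyl azide, CC(=O)Nc1ccc(cc1)S(=O)(=O)N=[N+]=[N-]
Why: Regitz diazo transfer occurs at the arylacetate methylene, the most acidic C–H in the molecule.

Step 15
Reactants: 22 aryldiazoacetate
Product: 23 allyl (3aR,7R,7aS)-7-({(2S,3R)-4-bromo-2-[3,4-bis(TBSO)phenyl]-7-(TBSO)-2,3-dihydro-1-benzofuran-3-carbonyl}oxy)-2,2-dimethyl-3a,6,7,7a-tetrahydro-1,3-benzodioxole-5-carboxylate
Conditions: Rh2(R-PTTL)4 [dirhodium tetrakis(N-phthaloyl-(R)-tert-leucinate)] (2 mol%), toluene (0.01 M), −60 °C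
Reagents that add atoms: none
Why: Intramolecular 1,5 C–H insertion of the donor/acceptor dirhodium carbenoid into the benzylic ether C–H is a known cis-selective dihydrobenzofuran synthesis, in which the chiral carboxylate catalyst sets C2 and C3 together through a concerted hydride-transfer-like transition state, while dilution and low temperature disfavour cyclopropanation of the remote allyl ester.

Step 16
Reactants: 23 cis-dihydrobenzofuran allyl ester
Product: 24 (3aR,7R,7aS)-7-({(2S,3R)-4-bromo-2-[3,4-bis(TBSO)phenyl]-7-(TBSO)-2,3-dihydro-1-benzofuran-3-carbonyl}oxy)-2,2-dimethyl-3a,6,7,7a-tetrahydro-1,3-benzodioxole-5-carboxylic acid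
Conditions: Pd(PPh3)4 (5 mol%), N-methylaniline, THF, rt
Reagents that add atoms: none
Why: Tsuji–Trost deallylation with the weakly basic N-methylaniline as allyl acceptor frees the shikimate carboxyl without a base strong enough to epimerize C3.

Step 17
Reactants: 24 bromo acid; 25 acrylic acid
Product: 26 (3aR,7R,7aS)-7-({(2S,3R)-4-[(E)-2-carboxyethenyl]-2-[3,4-bis(TBSO)phenyl]-7-(TBSO)-2,3-dihydro-1-benzofuran-3-carbonyl}oxy)-2,2-dimethyl-3a,6,7,7a-tetrahydro-1,3-benzodioxole-5-carboxylic acid
Conditions: Pd[P(t-Bu)3]2 (5 mol%), Cy2NMe (3.5 equiv), 1,4-dioxane, 45 °C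
Reagents that add atoms: none
Why: Mizoroki–Heck coupling of the aryl bromide with acrylic acid, where the bulky electron-rich phosphine catalyst allows a hindered amine base near ambient temperature so that the cis C3–H is not epimerized, and syn-insertion/syn-β-hydride elimination gives the E-alkene.

Step 18
Reactants: 26 protected diacid
Product: 27 (3R,4R,5R)-5-({(2S,3R)-4-[(E)-2-carboxyethenyl]-2-(3,4-dihydroxyphenyl)-7-hydroxy-2,3-dihydro-1-benzofuran-3-carbonyl}oxy)-3,4-dihydroxycyclohex-1-ene-1-carboxylic acid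
Conditions: HF (48% aq.), MeCN/H2O, 0 °C → rt
Reagents that add atoms: none
Why: Aqueous HF cleaves the three aryl silyl ethers and hydrolyses the acetonide under weakly acidic, non-basic conditions that avoid both C3 enolization and quinone-methide opening of the C2–O bond, and the hindered O5 ester survives.

**Compound list**

1 | allyl 2-(diethoxyphosphoryl)acetate | C=CCOC(=O)CP(=O)(OCC)OCC | starting material
2 | allyl 2-(diethoxyphosphoryl)-3-hydroxypropanoate | C=CCOC(=O)C(CO)P(=O)(OCC)OCC | intermediate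
3 | allyl 2-(diethoxyphosphoryl)acrylate | C=CCOC(=O)C(=C)P(=O)(OCC)OCC | intermediate
4 | (tert-butyldimethylsilyloxy)acetaldehyde | CC(C)(C)[Si](C)(C)OCC=O | starting material
5 | allyl (4R)-4-(tert-butyldimethylsilyloxy)-2-(diethoxyphosphoryl)-5-oxopentanoate (both C2 epimers) | C=CCOC(=O)C(C[C@@H](O[Si](C)(C)C(C)(C)C)C=O)P(=O)(OCC)OCC | intermediate
6 | allyl (4R,5S,6S)-4,6-bis(tert-butyldimethylsilyloxy)-2-(diethoxyphosphoryl)-5-hydroxy-7-oxoheptanoate | CC(C)(C)[Si](C)(C)O[C@H](CC(P(=O)(OCC)OCC)C(=O)OCC=C)[C@H](O)[C@H](O[Si](C)(C)C(C)(C)C)C=O | intermediate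
7 | allyl (3R,4S,5R)-3,5-bis(tert-butyldimethylsilyloxy)-4-hydroxycyclohex-1-ene-1-carboxylate | CC(C)(C)[Si](C)(C)O[C@@H]1CC(C(=O)OCC=C)=C[C@@H](O[Si](C)(C)C(C)(C)C)[C@H]1O | intermediate
8 | allyl (3R,4S,5R)-3,4,5-trihydroxycyclohex-1-ene-1-carboxylate (allyl shikimate) | O[C@@H]1CC(C(=O)OCC=C)=C[C@@H](O)[C@H]1O | intermediate
9 | allyl (3aR,7R,7aS)-7-hydroxy-2,2-dimethyl-3a,6,7,7a-tetrahydro-1,3-benzodioxole-5-carboxylate | O[C@@H]1CC(C(=O)OCC=C)=C[C@H]2OC(C)(C)O[C@@H]12 | intermediate
10 | (2,3-dimethoxyphenyl)acetic acid | COc1cccc(CC(=O)O)c1OC | starting material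
11 | (6-bromo-2,3-dimethoxyphenyl)acetic acid | COc1ccc(Br)c(CC(=O)O)c1OC | intermediate
12 | (6-bromo-2,3-dihydroxyphenyl)acetic acid | Oc1ccc(Br)c(CC(=O)O)c1O | intermediate
13 | 4-bromo-7-hydroxy-1-benzofuran-2(3H)-one | O=C1Cc2c(Br)ccc(O)c2O1 | intermediate
14 | 4-bromo-7-(tert-butyldimethylsilyloxy)-1-benzofuran-2(3H)-one | O=C1Cc2c(Br)ccc(O[Si](C)(C)C(C)(C)C)c2O1 | intermediate
15 | 3,4-dihydroxybenzaldehyde | O=Cc1ccc(O)c(O)c1 | starting material
16 | 3,4-bis(tert-butyldimethylsilyloxy)benzaldehyde | O=Cc1ccc(O[Si](C)(C)C(C)(C)C)c(O[Si](C)(C)C(C)(C)C)c1 | intermediate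
17 | [3,4-bis(tert-butyldimethylsilyloxy)phenyl]methanol | OCc1ccc(O[Si](C)(C)C(C)(C)C)c(O[Si](C)(C)C(C)(C)C)c1 | intermediate
18 | allyl [6-bromo-3-(tert-butyldimethylsilyloxy)-2-hydroxyphenyl]acetate | C=CCOC(=O)Cc1c(Br)ccc(O[Si](C)(C)C(C)(C)C)c1O | intermediate
19 | allyl [6-bromo-2-{[3,4-bis(tert-butyldimethylsilyloxy)phenyl]methoxy}-3-(tert-butyldimethylsilyloxy)phenyl]acetate | C=CCOC(=O)Cc1c(Br)ccc(O[Si](C)(C)C(C)(C)C)c1OCc1ccc(O[Si](C)(C)C(C)(C)C)c(O[Si](C)(C)C(C)(C)C)c1 | intermediate
20 | [6-bromo-2-{[3,4-bis(tert-butyldimethylsilyloxy)phenyl]methoxy}-3-(tert-butyldimethylsilyloxy)phenyl]acetic acid | OC(=O)Cc1c(Br)ccc(O[Si](C)(C)C(C)(C)C)c1OCc1ccc(O[Si](C)(C)C(C)(C)C)c(O[Si](C)(C)C(C)(C)C)c1 | intermediate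
21 | allyl (3aR,7R,7aS)-7-({[6-bromo-2-{[3,4-bis(TBSO)phenyl]methoxy}-3-(TBSO)phenyl]acetyl}oxy)-2,2-dimethyl-3a,6,7,7a-tetrahydro-1,3-benzodioxole-5-carboxylate | O=C(Cc1c(Br)ccc(O[Si](C)(C)C(C)(C)C)c1OCc1ccc(O[Si](C)(C)C(C)(C)C)c(O[Si](C)(C)C(C)(C)C)c1)O[C@@H]1CC(C(=O)OCC=C)=C[C@H]2OC(C)(C)O[C@@H]12 | intermediate
22 | allyl (3aR,7R,7aS)-7-({diazo[6-bromo-2-{[3,4-bis(TBSO)phenyl]methoxy}-3-(TBSO)phenyl]acetyl}oxy)-2,2-dimethyl-3a,6,7,7a-tetrahydro-1,3-benzodioxole-5-carboxylate | O=C(C(=[N+]=[N-])c1c(Br)ccc(O[Si](C)(C)C(C)(C)C)c1OCc1ccc(O[Si](C)(C)C(C)(C)C)c(O[Si](C)(C)C(C)(C)C)c1)O[C@@H]1CC(C(=O)OCC=C)=C[C@H]2OC(C)(C)O[C@@H]12 | intermediate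
23 | allyl (3aR,7R,7aS)-7-({(2S,3R)-4-bromo-2-[3,4-bis(TBSO)phenyl]-7-(TBSO)-2,3-dihydro-1-benzofuran-3-carbonyl}oxy)-2,2-dimethyl-3a,6,7,7a-tetrahydro-1,3-benzodioxole-5-carboxylate | Brc1ccc(O[Si](C)(C)C(C)(C)C)c2c1[C@@H](C(=O)O[C@@H]1CC(C(=O)OCC=C)=C[C@H]3OC(C)(C)O[C@@H]13)[C@@H](c1ccc(O[Si](C)(C)C(C)(C)C)c(O[Si](C)(C)C(C)(C)C)c1)O2 | intermediate
24 | (3aR,7R,7aS)-7-({(2S,3R)-4-bromo-2-[3,4-bis(TBSO)phenyl]-7-(TBSO)-2,3-dihydro-1-benzofuran-3-carbonyl}oxy)-2,2-dimethyl-3a,6,7,7a-tetrahydro-1,3-benzodioxole-5-carboxylic acid | Brc1ccc(O[Si](C)(C)C(C)(C)C)c2c1[C@@H](C(=O)O[C@@H]1CC(C(=O)O)=C[C@H]3OC(C)(C)O[C@@H]13)[C@@H](c1ccc(O[Si](C)(C)C(C)(C)C)c(O[Si](C)(C)C(C)(C)C)c1)O2 | intermediate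
25 | acrylic acid | C=CC(=O)O | starting material
26 | (3aR,7R,7aS)-7-({(2S,3R)-4-[(E)-2-carboxyethenyl]-2-[3,4-bis(TBSO)phenyl]-7-(TBSO)-2,3-dihydro-1-benzofuran-3-carbonyl}oxy)-2,2-dimethyl-3a,6,7,7a-tetrahydro-1,3-benzodioxole-5-carboxylic acid | O=C(O)/C=C/c1ccc(O[Si](C)(C)C(C)(C)C)c2c1[C@@H](C(=O)O[C@@H]1CC(C(=O)O)=C[C@H]3OC(C)(C)O[C@@H]13)[C@@H](c1ccc(O[Si](C)(C)C(C)(C)C)c(O[Si](C)(C)C(C)(C)C)c1)O2 | intermediate
27 | (3R,4R,5R)-5-({(2S,3R)-4-[(E)-2-carboxyethenyl]-2-(3,4-dihydroxyphenyl)-7-hydroxy-2,3-dihydro-1-benzofuran-3-carbonyl}oxy)-3,4-dihydroxycyclohex-1-ene-1-carboxylic acid | O=C(O)/C=C/c1ccc(O)c2c1[C@@H](C(=O)O[C@@H]1CC(C(=O)O)=C[C@@H](O)[C@H]1O)[C@@H](c1ccc(O)c(O)c1)O2 | target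

**Step count**

Total steps: 18. Longest linear sequence: 11 steps (steps 6, 7, 8, 11–18; the shikimate branch, steps 1–5 and 13–18, is equally long).

**Steps most likely to fail**

1. Step 3 (proposed new method). What may go wrong: self-aldol of the donor outcompeting the cross-aldol, enolization and epimerization of the α-silyloxy aldehyde acceptor under proline, poor facial selectivity if the catalyst and the resident C5 center are mismatched, or retro-aldol and β-elimination before ring closure. The fallback uses known chemistry, sets out from 5 and comes back at 8. A chelation-controlled Mukaiyama aldol addition of the enol silane (Z)-2-acetoxy-1-(trimethylsilyloxy)ethene to 5 (MgBr2·OEt2, CH2Cl2, −20 °C; substrate control of the kind used to build manno-configured triads from α-silyloxy aldehydes) gives allyl (4R,5R,6S)-6-acetoxy-4-(tert-butyldimethylsilyloxy)-2-(diethoxyphosphoryl)-5-hydroxy-7-oxoheptanoate F1. Separate ring-closing olefination under Masamune–Roush conditions (LiCl, i-Pr2NEt, MeCN, 0 °C) gives allyl 3-O-acetyl-5-O-(tert-butyldimethylsilyl)shikimate F2; any acetate migration to O4 is harmless. Acetate removal with K2CO3 (cat.) in allyl alcohol at 0 °C, where exchange at the allyl ester is degenerate, gives allyl 5-O-(tert-butyldimethylsilyl)shikimate F3, which under the conditions of step 4 gives 8.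

2. Step 15. What may go wrong: erosion of cis- and enantioselectivity through mismatch between the chiral catalyst and the chiral shikimate ester or through twisting of the carbenoid by the ortho bromine, and competing insertion into shikimate C–H bonds or cyclopropanation of the allyl group. The fallback sets out from 20 and comes back at 23; it moves the insertion onto a simple achiral ester, the substrate class for which the cis-selective process is established. Acid 20 is esterified with 2,2,2-trichloroethanol (EDC·HCl, DMAP) to 2,2,2-trichloroethyl [6-bromo-2-{[3,4-bis(TBSO)phenyl]methoxy}-3-(TBSO)phenyl]acetate F4. Diazo transfer (p-ABSA, DBU) gives 2,2,2-trichloroethyl diazo[6-bromo-2-{[3,4-bis(TBSO)phenyl]methoxy}-3-(TBSO)phenyl]acetate F5. Rh2(R-PTTL)4 in toluene at −60 °C gives 2,2,2-trichloroethyl (2S,3R)-4-bromo-2-[3,4-bis(TBSO)phenyl]-7-(TBSO)-2,3-dihydro-1-benzofuran-3-carboxylate F6. Zn in AcOH/THF at rt then gives (2S,3R)-4-bromo-2-[3,4-bis(TBSO)phenyl]-7-(TBSO)-2,3-dihydro-1-benzofuran-3-carboxylic acid F7 without base. F7 is esterified with 9 (EDC·HCl, DMAP 5 mol%, CH2Cl2, −20 °C, to limit C3 epimerization) to give 23.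

3. Step 17. What may go wrong: base-mediated epimerization at C3 during a slow coupling, or sluggish oxidative addition into the hindered, electron-rich aryl bromide in the presence of two carboxylates. The fallback sets out from 24 and comes back at 26. It replaces the base-dependent Heck reaction by a base-free Stille coupling of 24 with (E)-3-(tributylstannyl)acrylic acid (Pd2(dba)3, tri(2-furyl)phosphine, CuI, NMP, 50 °C), in which the E-alkene is carried in by the stannane; it gives 26 directly and no new compound arises (F0).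

**Further compounds**

F1 | step 3 | allyl (4R,5R,6S)-6-acetoxy-4-(tert-butyldimethylsilyloxy)-2-(diethoxyphosphoryl)-5-hydroxy-7-oxoheptanoate | CC(C)(C)[Si](C)(C)O[C@H](CC(P(=O)(OCC)OCC)C(=O)OCC=C)[C@H](O)[C@H](OC(C)=O)C=O
F2 | step 3 | allyl 3-O-acetyl-5-O-(tert-butyldimethylsilyl)shikimate | CC(C)(C)[Si](C)(C)O[C@@H]1CC(C(=O)OCC=C)=C[C@@H](OC(C)=O)[C@H]1O
F3 | step 3 | allyl 5-O-(tert-butyldimethylsilyl)shikimate | CC(C)(C)[Si](C)(C)O[C@@H]1CC(C(=O)OCC=C)=C[C@@H](O)[C@H]1O
F4 | step 15 | 2,2,2-trichloroethyl [6-bromo-2-{[3,4-bis(TBSO)phenyl]methoxy}-3-(TBSO)phenyl]acetate | O=C(Cc1c(Br)ccc(O[Si](C)(C)C(C)(C)C)c1OCc1ccc(O[Si](C)(C)C(C)(C)C)c(O[Si](C)(C)C(C)(C)C)c1)OCC(Cl)(Cl)Cl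
F5 | step 15 | 2,2,2-trichloroethyl diazo[6-bromo-2-{[3,4-bis(TBSO)phenyl]methoxy}-3-(TBSO)phenyl]acetate | O=C(C(=[N+]=[N-])c1c(Br)ccc(O[Si](C)(C)C(C)(C)C)c1OCc1ccc(O[Si](C)(C)C(C)(C)C)c(O[Si](C)(C)C(C)(C)C)c1)OCC(Cl)(Cl)Cl
F6 | step 15 | 2,2,2-trichloroethyl (2S,3R)-4-bromo-2-[3,4-bis(TBSO)phenyl]-7-(TBSO)-2,3-dihydro-1-benzofuran-3-carboxylate | Brc1ccc(O[Si](C)(C)C(C)(C)C)c2c1[C@@H](C(=O)OCC(Cl)(Cl)Cl)[C@@H](c1ccc(O[Si](C)(C)C(C)(C)C)c(O[Si](C)(C)C(C)(C)C)c1)O2
F7 | step 15 | (2S,3R)-4-bromo-2-[3,4-bis(TBSO)phenyl]-7-(TBSO)-2,3-dihydro-1-benzofuran-3-carboxylic acid | Brc1ccc(O[Si](C)(C)C(C)(C)C)c2c1[C@@H](C(=O)O)[C@@H](c1ccc(O[Si](C)(C)C(C)(C)C)c(O[Si](C)(C)C(C)(C)C)c1)O2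
F0 | step 17 | none | none
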